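**Retrosynthetic overview**
1. Target ⇐ nonamethyl ether 24 (BBr3) ⇐ aldehyde 21 + phosphonium salt 22 (Wittig at C6) ⇐ C6 nitrile 19.
2. Upper dihydrofuran ring (O1–C2–C3–C3a–C7a), formed last: the C2 alkoxide oxygen attacks aromatic C7a of ring A (C3a, C4, C5, C6, C7, C7a) with loss of fluoride; in the same pot C3 equilibrates to trans and methoxide replaces the second fluoride at C4.
3. Enabling feature: in ring A, C3a lies between two oxygen-bearing carbons (C4–OH and C7a–O1) and is para to C6, which carries the styryl carbon. This local twofold symmetry lets both oxygens enter at the two equivalent C–F bonds of a 2,6-difluoro-4-cyanophenyl group (from 3,4,5-trifluorobenzonitrile); the C6 nitrile activates the ring, acidifies C3–H and later becomes the styryl carbon.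
4. Open-chain precursor: C3–C3a bond by SNAr of a ketone enolate on 3,4,5-trifluorobenzonitrile; C2 by catalyst-controlled transfer hydrogenation; the ketone from the C7′ nitrile of the lower benzofuran and a benzylic Grignard reagent.
5. Lower dihydrofuran ring (O1′–C2′–C3′–C3a′–C7a′), formed first: deoxybenzoin α-arylation, transfer hydrogenation with dynamic kinetic resolution, SNAr closure on the fluoride ortho to the nitrile.

Key step: step 9

Remark: benzofuran locants are used throughout, unprimed for the upper (styryl-bearing) ring system and primed for the lower one; in open-chain precursors C7 and C8 are the future C2 and C3. All phenols are carried as methyl ethers. The target is (2S,3S,2′S,3′S), both rings trans.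

**Step 1**
Reactants: 1 1,3-dimethoxybenzene; 2 (3,5-dimethoxyphenyl)acetic acid
Product: 4 1-(2,4-dimethoxyphenyl)-2-(3,5-dimethoxyphenyl)ethan-1-one, via mixed anhydride 3 (not isolated)
Conditions: 2, (CF3CO)2O, 85% H3PO4 (cat.), CH2Cl2, 0 °C; then 1 (3 equiv), 0 → 25 °C
Reagents that add atoms: none
Why: Friedel–Crafts acylation through the acyl trifluoroacetate; 1,3-dimethoxybenzene should react at C4 (para to one methoxy, ortho to the other), and its excess suppresses self-acylation of 2.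

**Step 2**
Reactants: 5 2-fluoro-4-methoxybenzonitrile
Product: 7 3-bromo-2-fluoro-4-methoxybenzonitrile, via aryllithium 6 (not isolated)
Conditions: LiN(i-Pr)2, THF, −78 °C; then BrCl2C–CCl2Br, −78 → 0 °C
Reagents that add atoms: 1,2-dibromo-1,1,2,2-tetrachloroethane, BrC(Cl)(Cl)C(Cl)(Cl)Br
Why: Directed ortho-lithiation at the C–H flanked by fluorine and methoxy (the most acidic ring position), then electrophilic bromination at −78 °C, below the temperature at which LiF is lost to an aryne.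

**Step 3**
Reactants: 4 1-(2,4-dimethoxyphenyl)-2-(3,5-dimethoxyphenyl)ethan-1-one; 7 3-bromo-2-fluoro-4-methoxybenzonitrile
Product: 8 3-[2-(2,4-dimethoxyphenyl)-1-(3,5-dimethoxyphenyl)-2-oxoethyl]-2-fluoro-4-methoxybenzonitrile (racemic, labile methine)
Conditions: Pd(OAc)2 (5 mol %), XPhos (10 mol %), K3PO4, toluene, 80 °C
Reagents that add atoms: none
Why: Palladium-catalysed ketone α-arylation of a deoxybenzoin to a 1,2,2-triarylethanone; the phosphate base in toluene should leave the activated fluoride alone, and no stereocontrol is needed because the new methine is labile.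

**Step 4**
Reactants: 8 3-[2-(2,4-dimethoxyphenyl)-1-(3,5-dimethoxyphenyl)-2-oxoethyl]-2-fluoro-4-methoxybenzonitrile
Product: 9 3-[(1S,2S)-2-(2,4-dimethoxyphenyl)-1-(3,5-dimethoxyphenyl)-2-hydroxyethyl]-2-fluoro-4-methoxybenzonitrile
Conditions: RuCl[(S,S)-TsDPEN](p-cymene) (2 mol %), HCO2H/Et3N (5:2), DMF, 40 °C
Reagents that add atoms: none
Why: Noyori–Ikariya asymmetric transfer hydrogenation with dynamic kinetic resolution: the acidic diaryl methine epimerises through the enol, the (S,S)-catalyst should give the S carbinol (aryl ketone sense, as for acetophenone), and Felkin–Anh preference (the electron-poor, di-ortho-substituted aryl anti to hydride) should select the (1S,2S) alcohol that leads to the trans ring.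

**Step 5**
Reactants: 9 3-[(1S,2S)-2-(2,4-dimethoxyphenyl)-1-(3,5-dimethoxyphenyl)-2-hydroxyethyl]-2-fluoro-4-methoxybenzonitrile
Product: 10 (2S,3S)-2-(2,4-dimethoxyphenyl)-3-(3,5-dimethoxyphenyl)-4-methoxy-2,3-dihydro-1-benzofuran-7-carbonitrile
Conditions: NaH (1.1 equiv), THF, 0 → 25 °C
Reagents that add atoms: none
Why: Intramolecular SNAr (5-exo) of the alkoxide on the fluoride ortho to the nitrile closes the lower dihydrofuran with retention at both stereocentres, so the (1S,2S) alcohol should give the trans (2S,3S) ring.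

**Step 6**
Reactants: 10 (2S,3S)-2-(2,4-dimethoxyphenyl)-3-(3,5-dimethoxyphenyl)-4-methoxy-2,3-dihydro-1-benzofuran-7-carbonitrile; 11 1-(chloromethyl)-3,5-dimethoxybenzene
Product: 14 1-[(2S,3S)-2-(2,4-dimethoxyphenyl)-3-(3,5-dimethoxyphenyl)-4-methoxy-2,3-dihydro-1-benzofuran-7-yl]-2-(3,5-dimethoxyphenyl)ethan-1-one, via benzylic Grignard reagent 12 (not isolated), via chloromagnesium ketimide 13 (not isolated)
Conditions: 11, Mg, THF, 0 → 25 °C; then 10, THF, 50 °C; then 1 M aq. HCl, 0 °C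
Reagents that add atoms: water, O
Why: Grignard addition to an aryl nitrile stops at the ketimide, and brief cold acidic hydrolysis should give the deoxybenzoin without touching the ring stereocentres, which carry no acidic hydrogen here.

**Step 7**
Reactants: 14 1-[(2S,3S)-2-(2,4-dimethoxyphenyl)-3-(3,5-dimethoxyphenyl)-4-methoxy-2,3-dihydro-1-benzofuran-7-yl]-2-(3,5-dimethoxyphenyl)ethan-1-one; 15 3,4,5-trifluorobenzonitrile
Product: 16 4-{2-[(2S,3S)-2-(2,4-dimethoxyphenyl)-3-(3,5-dimethoxyphenyl)-4-methoxy-2,3-dihydro-1-benzofuran-7-yl]-1-(3,5-dimethoxyphenyl)-2-oxoethyl}-3,5-difluorobenzonitrile (labile methine, both epimers)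
Conditions: NaH (2.2 equiv), DMF, 0 → 25 °C
Reagents that add atoms: none
Why: SNAr C-arylation of the ketone enolate at C4 of 15 (para to the nitrile, flanked by two fluorines), the position that carbon and heteroatom nucleophiles attack in this arene; the product rests as its unreactive enolate.

**Step 8**
Reactants: 16 4-{2-[(2S,3S)-2-(2,4-dimethoxyphenyl)-3-(3,5-dimethoxyphenyl)-4-methoxy-2,3-dihydro-1-benzofuran-7-yl]-1-(3,5-dimethoxyphenyl)-2-oxoethyl}-3,5-difluorobenzonitrile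
Product: 17 4-{(2S)-2-[(2S,3S)-2-(2,4-dimethoxyphenyl)-3-(3,5-dimethoxyphenyl)-4-methoxy-2,3-dihydro-1-benzofuran-7-yl]-1-(3,5-dimethoxyphenyl)-2-hydroxyethyl}-3,5-difluorobenzonitrile (S at the carbinol carbon C7; both epimers at the methine C8, S expected to dominate)
Conditions: RuCl[(S,S)-TsDPEN](p-cymene) (2 mol %), HCO2H/Et3N (5:2), DMF, 40 °C
Reagents that add atoms: none
Why: Noyori–Ikariya asymmetric transfer hydrogenation should fix the carbinol carbon as S by catalyst control (same sense and catalyst as step 4) while the methine equilibrates through the enol; the methine configuration need not be controlled because step 9 is convergent.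

**Step 9**
Reactants: 17 4-{(2S)-2-[(2S,3S)-2-(2,4-dimethoxyphenyl)-3-(3,5-dimethoxyphenyl)-4-methoxy-2,3-dihydro-1-benzofuran-7-yl]-1-(3,5-dimethoxyphenyl)-2-hydroxyethyl}-3,5-difluorobenzonitrile
Product: 19 (2S,3S)-2-[(2S,3S)-2-(2,4-dimethoxyphenyl)-3-(3,5-dimethoxyphenyl)-4-methoxy-2,3-dihydro-1-benzofuran-7-yl]-3-(3,5-dimethoxyphenyl)-4-methoxy-2,3-dihydro-1-benzofuran-6-carbonitrile, via fluoro dihydrobenzofuran 18 (not isolated)
Conditions: NaH (1.1 equiv), THF, 0 → 40 °C; then NaOMe (25 wt % in MeOH, 6 equiv), DMSO, 100 °C (THF distilled off), one pot, degassed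
Reagents that add atoms: sodium methoxide, C[O-].[Na+]
Why: The sodium alkoxide of 17 adds to C7a of the 2,6-difluoro-4-cyanophenyl ring and fluoride leaves from the Meisenheimer anion (addition–elimination SNAr), forming the O1–C7a bond; the closest known reaction type is the base-mediated cyclisation of 2-(2-fluoroaryl)ethanols to 2,3-dihydrobenzofurans, here helped by the meta nitrile and the second fluorine. The furan ring closes in the 5-exo-trig mode with retention at C2, because no bond to C2 is made or broken, and since the two ortho fluorines are interchanged by rotation about C3–C3a no regioisomer can form. The only new stereocentre, C3, is set under thermodynamic control: its hydrogen is benzylic and para to the nitrile, so methoxide exchanges it and both C8 epimers of 17 (and any cis ring) should converge on the 2,3-trans (2S,3S) ring, the controlling element being the C2 aryl group fixed in step 8. In the second stage methoxide replaces the fluoride left at C4 (intermolecular SNAr meta to the nitrile, as in the stepwise alkoxylation of 3,5-difluorobenzonitrile), which places the second oxygen on ring A. The step needs ring closure to outrun loss of water or retro-addition from the open-chain anion, which the sodium counter-ion in THF should secure because the alkoxide is formed first and cyclises, and it needs only one intermolecular substitution, which is secured by adding methoxide after the ring is closed (the reverse order would give the same product).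

**Step 10**
Reactants: 19 (2S,3S)-2-[(2S,3S)-2-(2,4-dimethoxyphenyl)-3-(3,5-dimethoxyphenyl)-4-methoxy-2,3-dihydro-1-benzofuran-7-yl]-3-(3,5-dimethoxyphenyl)-4-methoxy-2,3-dihydro-1-benzofuran-6-carbonitrile
Product: 21 (2S,3S)-2-[(2S,3S)-2-(2,4-dimethoxyphenyl)-3-(3,5-dimethoxyphenyl)-4-methoxy-2,3-dihydro-1-benzofuran-7-yl]-3-(3,5-dimethoxyphenyl)-4-methoxy-2,3-dihydro-1-benzofuran-6-carbaldehyde, via aluminium aldimine 20 (not isolated)
Conditions: i-Bu2AlH (1.3 equiv), CH2Cl2, −78 °C; then aq. KNaC4H4O6, 25 °C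
Reagents that add atoms: water, O
Why: Partial reduction of the nitrile with i-Bu2AlH stops at the N-aluminio aldimine, which hydrolyses on work-up to the aldehyde; ethers and stereocentres are not affected.

**Step 11**
Reactants: 21 (2S,3S)-2-[(2S,3S)-2-(2,4-dimethoxyphenyl)-3-(3,5-dimethoxyphenyl)-4-methoxy-2,3-dihydro-1-benzofuran-7-yl]-3-(3,5-dimethoxyphenyl)-4-methoxy-2,3-dihydro-1-benzofuran-6-carbaldehyde; 22 (4-methoxybenzyl)triphenylphosphonium chloride
Product: 24 (2S,3S)-2-[(2S,3S)-2-(2,4-dimethoxyphenyl)-3-(3,5-dimethoxyphenyl)-4-methoxy-2,3-dihydro-1-benzofuran-7-yl]-3-(3,5-dimethoxyphenyl)-4-methoxy-6-[(E)-2-(4-methoxyphenyl)ethenyl]-2,3-dihydro-1-benzofuran, via Z stilbene 23 (not isolated)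
Conditions: K2CO3, 18-crown-6 (cat.), CH2Cl2, 40 °C; then PhSSPh (10 mol %), THF, 65 °C
Reagents that add atoms: none
Why: Wittig olefination with a semi-stabilised benzylic ylide under weak-base conditions, chosen because the ylide is too weakly basic to ionise the C3–H para to the aldehyde (a phosphonate carbanion would be quenched by it), followed by thiyl-radical Z → E isomerisation to the thermodynamic E stilbene.

**Step 12**
Reactants: 24 (2S,3S)-2-[(2S,3S)-2-(2,4-dimethoxyphenyl)-3-(3,5-dimethoxyphenyl)-4-methoxy-2,3-dihydro-1-benzofuran-7-yl]-3-(3,5-dimethoxyphenyl)-4-methoxy-6-[(E)-2-(4-methoxyphenyl)ethenyl]-2,3-dihydro-1-benzofuran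
Product: 25 gnetumontanin B
Conditions: BBr3 (excess), CH2Cl2, −78 → 0 °C; then MeOH, H2O
Reagents that add atoms: none
Why: Lewis-acid cleavage of all nine aryl methyl ethers, the usual end-game for oligostilbenes; both C2–O bonds carry 2,4-dioxygenated aryl groups, so any ionisation should re-close to the more stable trans rings with C3 and C3′ unchanged.

**Compound list**
1 | 1,3-dimethoxybenzene | COc1cccc(OC)c1 | starting material
2 | (3,5-dimethoxyphenyl)acetic acid | COc1cc(CC(=O)O)cc(OC)c1 | starting material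
3 | (3,5-dimethoxyphenyl)acetic trifluoroacetic anhydride | COc1cc(CC(=O)OC(=O)C(F)(F)F)cc(OC)c1 | intermediate
4 | 1-(2,4-dimethoxyphenyl)-2-(3,5-dimethoxyphenyl)ethan-1-one | O=C(Cc1cc(OC)cc(OC)c1)c1ccc(OC)cc1OC | intermediate
5 | 2-fluoro-4-methoxybenzonitrile | N#Cc1ccc(OC)cc1F | starting material
6 | 3-cyano-2-fluoro-6-methoxyphenyllithium | N#Cc1ccc(OC)c([Li])c1F | intermediate
7 | 3-bromo-2-fluoro-4-methoxybenzonitrile | N#Cc1ccc(OC)c(Br)c1F | intermediate
8 | 3-[2-(2,4-dimethoxyphenyl)-1-(3,5-dimethoxyphenyl)-2-oxoethyl]-2-fluoro-4-methoxybenzonitrile (racemic) | O=C(c1ccc(OC)cc1OC)C(c1c(F)c(C#N)ccc1OC)c1cc(OC)cc(OC)c1 | intermediate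
9 | 3-[(1S,2S)-2-(2,4-dimethoxyphenyl)-1-(3,5-dimethoxyphenyl)-2-hydroxyethyl]-2-fluoro-4-methoxybenzonitrile | O[C@H](c1ccc(OC)cc1OC)[C@H](c1c(F)c(C#N)ccc1OC)c1cc(OC)cc(OC)c1 | intermediate
10 | (2S,3S)-2-(2,4-dimethoxyphenyl)-3-(3,5-dimethoxyphenyl)-4-methoxy-2,3-dihydro-1-benzofuran-7-carbonitrile | N#Cc1ccc(OC)c2c1O[C@H](c1ccc(OC)cc1OC)[C@H]2c1cc(OC)cc(OC)c1 | intermediate
11 | 1-(chloromethyl)-3,5-dimethoxybenzene | COc1cc(CCl)cc(OC)c1 | starting material
12 | (3,5-dimethoxybenzyl)magnesium chloride | COc1cc(C[Mg]Cl)cc(OC)c1 | intermediate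
13 | chloromagnesium ketimide of 14 | Cl[Mg]N=C(Cc1cc(OC)cc(OC)c1)c1ccc(OC)c2c1O[C@H](c1ccc(OC)cc1OC)[C@H]2c1cc(OC)cc(OC)c1 | intermediate
14 | 1-[(2S,3S)-2-(2,4-dimethoxyphenyl)-3-(3,5-dimethoxyphenyl)-4-methoxy-2,3-dihydro-1-benzofuran-7-yl]-2-(3,5-dimethoxyphenyl)ethan-1-one | O=C(Cc1cc(OC)cc(OC)c1)c1ccc(OC)c2c1O[C@H](c1ccc(OC)cc1OC)[C@H]2c1cc(OC)cc(OC)c1 | intermediate
15 | 3,4,5-trifluorobenzonitrile | N#Cc1cc(F)c(F)c(F)c1 | starting material
16 | 4-{2-[(2S,3S)-2-(2,4-dimethoxyphenyl)-3-(3,5-dimethoxyphenyl)-4-methoxy-2,3-dihydro-1-benzofuran-7-yl]-1-(3,5-dimethoxyphenyl)-2-oxoethyl}-3,5-difluorobenzonitrile (both methine epimers) | O=C(c1ccc(OC)c2c1O[C@H](c1ccc(OC)cc1OC)[C@H]2c1cc(OC)cc(OC)c1)C(c1c(F)cc(C#N)cc1F)c1cc(OC)cc(OC)c1 | intermediate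
17 | 4-{(2S)-2-[(2S,3S)-2-(2,4-dimethoxyphenyl)-3-(3,5-dimethoxyphenyl)-4-methoxy-2,3-dihydro-1-benzofuran-7-yl]-1-(3,5-dimethoxyphenyl)-2-hydroxyethyl}-3,5-difluorobenzonitrile (both methine epimers) | O[C@H](c1ccc(OC)c2c1O[C@H](c1ccc(OC)cc1OC)[C@H]2c1cc(OC)cc(OC)c1)C(c1c(F)cc(C#N)cc1F)c1cc(OC)cc(OC)c1 | intermediate
18 | (2S,3S)-2-[(2S,3S)-2-(2,4-dimethoxyphenyl)-3-(3,5-dimethoxyphenyl)-4-methoxy-2,3-dihydro-1-benzofuran-7-yl]-3-(3,5-dimethoxyphenyl)-4-fluoro-2,3-dihydro-1-benzofuran-6-carbonitrile | N#Cc1cc(F)c2c(c1)O[C@H](c1ccc(OC)c3c1O[C@H](c1ccc(OC)cc1OC)[C@H]3c1cc(OC)cc(OC)c1)[C@H]2c1cc(OC)cc(OC)c1 | intermediate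
19 | (2S,3S)-2-[(2S,3S)-2-(2,4-dimethoxyphenyl)-3-(3,5-dimethoxyphenyl)-4-methoxy-2,3-dihydro-1-benzofuran-7-yl]-3-(3,5-dimethoxyphenyl)-4-methoxy-2,3-dihydro-1-benzofuran-6-carbonitrile | N#Cc1cc(OC)c2c(c1)O[C@H](c1ccc(OC)c3c1O[C@H](c1ccc(OC)cc1OC)[C@H]3c1cc(OC)cc(OC)c1)[C@H]2c1cc(OC)cc(OC)c1 | intermediate
20 | N-(diisobutylaluminio)aldimine of 21 | CC(C)C[Al](CC(C)C)N=Cc1cc(OC)c2c(c1)O[C@H](c1ccc(OC)c3c1O[C@H](c1ccc(OC)cc1OC)[C@H]3c1cc(OC)cc(OC)c1)[C@H]2c1cc(OC)cc(OC)c1 | intermediate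
21 | (2S,3S)-2-[(2S,3S)-2-(2,4-dimethoxyphenyl)-3-(3,5-dimethoxyphenyl)-4-methoxy-2,3-dihydro-1-benzofuran-7-yl]-3-(3,5-dimethoxyphenyl)-4-methoxy-2,3-dihydro-1-benzofuran-6-carbaldehyde | O=Cc1cc(OC)c2c(c1)O[C@H](c1ccc(OC)c3c1O[C@H](c1ccc(OC)cc1OC)[C@H]3c1cc(OC)cc(OC)c1)[C@H]2c1cc(OC)cc(OC)c1 | intermediate
22 | (4-methoxybenzyl)triphenylphosphonium chloride | COc1ccc(C[P+](c2ccccc2)(c2ccccc2)c2ccccc2)cc1.[Cl-] | starting material
23 | Z isomer of 24 | COc1ccc(/C=C\c2cc(OC)c3c(c2)O[C@H](c2ccc(OC)c4c2O[C@H](c2ccc(OC)cc2OC)[C@H]4c2cc(OC)cc(OC)c2)[C@H]3c2cc(OC)cc(OC)c2)cc1 | intermediate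
24 | gnetumontanin B nonamethyl ether, (2S,3S,2′S,3′S), E alkene | COc1ccc(/C=C/c2cc(OC)c3c(c2)O[C@H](c2ccc(OC)c4c2O[C@H](c2ccc(OC)cc2OC)[C@H]4c2cc(OC)cc(OC)c2)[C@H]3c2cc(OC)cc(OC)c2)cc1 | intermediate
25 | gnetumontanin B | Oc1ccc(/C=C/c2cc(O)c3c(c2)O[C@H](c2ccc(O)c4c2O[C@H](c2ccc(O)cc2O)[C@H]4c2cc(O)cc(O)c2)[C@H]3c2cc(O)cc(O)c2)cc1 | target

**Totals**
Total step count: 12. Longest linear sequence: 11 steps (5 → 25 through steps 2–12; the branch 1 + 2 → 4 joins at step 3).

**Steps most likely to fail**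

1. Step 9. In the open-chain anion the methine C–H para to the nitrile is more acidic than the O–H, so proton transfer to carbon followed by loss of hydroxide, or C7–C8 retro-addition (which would also scramble C2), may outrun ring closure. In the second stage, ionisation at C3 deactivates ring A towards methoxide, so the fluoride exchange may stall, and long heating may open the furan by β-elimination of the aryloxide. The fallback sets out from 14 and comes back at 19, and forms the same O–aryl bond by palladium catalysis under weak base. Ketone 14 is arylated (NaH, DMF) with commercial 3,5-dichloro-4-fluorobenzonitrile, whose fluoride para to the nitrile is displaced, to give the dichloro ketone F1. Transfer hydrogenation as in step 8 gives the (S)-carbinol, dichloro alcohol F2. Intramolecular etherification (Pd(OAc)2, t-BuXPhos, Cs2CO3, toluene, 80 °C) gives the chloro dihydrobenzofuran F3. A second palladium-catalysed C–O coupling with methanol (Pd(OAc)2, t-BuBrettPhos, Cs2CO3, MeOH/toluene, 80 °C) replaces the remaining chloride and should deliver 19; the carbonate is basic enough to equilibrate C3 to trans.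

2. Step 12. Acid-promoted reactions may compete with demethylation: electrophilic cyclisation of the electron-rich stilbene onto the resorcinol ring at C3, addition of HBr to the alkene, and ionisation of the benzylic C2–O bonds. The fallback sets out from 21 and comes back at 25, and moves the ether cleavage to a stage without the alkene. BBr3 on 21 gives the octaphenol aldehyde F4, and TBSCl/imidazole in DMF gives the octakis(tert-butyldimethylsilyl) aldehyde F5. Wittig olefination under the step 11 conditions with {4-[(tert-butyldimethylsilyl)oxy]benzyl}triphenylphosphonium bromide F6 (from (4-hydroxybenzyl)triphenylphosphonium bromide, TBSCl and imidazole) gives first the Z nonasilyl stilbene F7 and, after PhSSPh isomerisation, the E nonasilyl stilbene F8. Bu4NF/AcOH in THF at 0 °C then removes all nine silyl groups to give 25.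

3. Step 4. Hydride transfer to a hindered, easily enolised 1,2,2-triarylethanone may be slow, and discrimination of the carbonyl faces or of the two α-aryl groups may be poor; the same reaction type is used in step 8, where step 9 corrects the methine. The fallback sets out from 8 and comes back at 10, and replaces asymmetric catalysis by resolution. NaBH4 in MeOH/THF at −20 °C (Felkin–Anh control) should give the racemic anti alcohol F9. Cyclisation as in step 5 gives the racemic trans nitrile F10, and preparative chromatography on a chiral stationary phase separates the (2S,3S) enantiomer, which is 10.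

**Further compounds**
F1 | step 9 | 3,5-dichloro-4-{2-[(2S,3S)-2-(2,4-dimethoxyphenyl)-3-(3,5-dimethoxyphenyl)-4-methoxy-2,3-dihydro-1-benzofuran-7-yl]-1-(3,5-dimethoxyphenyl)-2-oxoethyl}benzonitrile | O=C(c1ccc(OC)c2c1O[C@H](c1ccc(OC)cc1OC)[C@H]2c1cc(OC)cc(OC)c1)C(c1c(Cl)cc(C#N)cc1Cl)c1cc(OC)cc(OC)c1
F2 | step 9 | 3,5-dichloro-4-{(2S)-2-[(2S,3S)-2-(2,4-dimethoxyphenyl)-3-(3,5-dimethoxyphenyl)-4-methoxy-2,3-dihydro-1-benzofuran-7-yl]-1-(3,5-dimethoxyphenyl)-2-hydroxyethyl}benzonitrile | O[C@H](c1ccc(OC)c2c1O[C@H](c1ccc(OC)cc1OC)[C@H]2c1cc(OC)cc(OC)c1)C(c1c(Cl)cc(C#N)cc1Cl)c1cc(OC)cc(OC)c1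
F3 | step 9 | (2S,3S)-4-chloro-2-[(2S,3S)-2-(2,4-dimethoxyphenyl)-3-(3,5-dimethoxyphenyl)-4-methoxy-2,3-dihydro-1-benzofuran-7-yl]-3-(3,5-dimethoxyphenyl)-2,3-dihydro-1-benzofuran-6-carbonitrile | N#Cc1cc(Cl)c2c(c1)O[C@H](c1ccc(OC)c3c1O[C@H](c1ccc(OC)cc1OC)[C@H]3c1cc(OC)cc(OC)c1)[C@H]2c1cc(OC)cc(OC)c1
F4 | step 12 | octaphenol aldehyde (21 with all eight methyl ethers cleaved) | O=Cc1cc(O)c2c(c1)O[C@H](c1ccc(O)c3c1O[C@H](c1ccc(O)cc1O)[C@H]3c1cc(O)cc(O)c1)[C@H]2c1cc(O)cc(O)c1
F5 | step 12 | octakis(tert-butyldimethylsilyl) ether of F4 | O=Cc1cc(O[Si](C)(C)C(C)(C)C)c2c(c1)O[C@H](c1ccc(O[Si](C)(C)C(C)(C)C)c3c1O[C@H](c1ccc(O[Si](C)(C)C(C)(C)C)cc1O[Si](C)(C)C(C)(C)C)[C@H]3c1cc(O[Si](C)(C)C(C)(C)C)cc(O[Si](C)(C)C(C)(C)C)c1)[C@H]2c1cc(O[Si](C)(C)C(C)(C)C)cc(O[Si](C)(C)C(C)(C)C)c1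
F6 | step 12 | {4-[(tert-butyldimethylsilyl)oxy]benzyl}triphenylphosphonium bromide | CC(C)(C)[Si](C)(C)Oc1ccc(C[P+](c2ccccc2)(c2ccccc2)c2ccccc2)cc1.[Br-]
F7 | step 12 | Z nonakis(tert-butyldimethylsilyl) ether of gnetumontanin B | CC(C)(C)[Si](C)(C)Oc1ccc(/C=C\c2cc(O[Si](C)(C)C(C)(C)C)c3c(c2)O[C@H](c2ccc(O[Si](C)(C)C(C)(C)C)c4c2O[C@H](c2ccc(O[Si](C)(C)C(C)(C)C)cc2O[Si](C)(C)C(C)(C)C)[C@H]4c2cc(O[Si](C)(C)C(C)(C)C)cc(O[Si](C)(C)C(C)(C)C)c2)[C@H]3c2cc(O[Si](C)(C)C(C)(C)C)cc(O[Si](C)(C)C(C)(C)C)c2)cc1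
F8 | step 12 | E nonakis(tert-butyldimethylsilyl) ether of gnetumontanin B | CC(C)(C)[Si](C)(C)Oc1ccc(/C=C/c2cc(O[Si](C)(C)C(C)(C)C)c3c(c2)O[C@H](c2ccc(O[Si](C)(C)C(C)(C)C)c4c2O[C@H](c2ccc(O[Si](C)(C)C(C)(C)C)cc2O[Si](C)(C)C(C)(C)C)[C@H]4c2cc(O[Si](C)(C)C(C)(C)C)cc(O[Si](C)(C)C(C)(C)C)c2)[C@H]3c2cc(O[Si](C)(C)C(C)(C)C)cc(O[Si](C)(C)C(C)(C)C)c2)cc1
F9 | step 4 | racemic anti alcohol, (1S,2S) and (1R,2R) forms of 9 | O[C@H](c1ccc(OC)cc1OC)[C@H](c1c(F)c(C#N)ccc1OC)c1cc(OC)cc(OC)c1.O[C@@H](c1ccc(OC)cc1OC)[C@@H](c1c(F)c(C#N)ccc1OC)c1cc(OC)cc(OC)c1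
F10 | step 4 | racemic trans nitrile, (2S,3S) and (2R,3R) forms of 10 | N#Cc1ccc(OC)c2c1O[C@H](c1ccc(OC)cc1OC)[C@H]2c1cc(OC)cc(OC)c1.N#Cc1ccc(OC)c2c1O[C@@H](c1ccc(OC)cc1OC)[C@@H]2c1cc(OC)cc(OC)c1
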